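Abietane numbering is used throughout: ring A is C1–C5 and C10, ring B is C5–C10, ring C is the arene C8, C9, C11–C14, and C20 is the carbon on C10. The α face is the face opposite to C20.

## Analysis of the target

The target is an abietane in which C20 (an OCH2 group on C10) is tied through oxygen to the benzylic carbon C7. Ring B is therefore the carbocyclic half of a 2-oxabicyclo[2.2.2]octane with bridgeheads C7 and C10, fused to a catechol (ring C) and to a chair ring A.

There are four stereocenters: C2 (S), C5 (S), C7 (S) and C10 (R). C5 and C10 define a trans A/B fusion (H5 α, C20 β). C7 is not independent, because the bridge can only span the β face. The C2 acetate is α and equatorial, so it is trans to C20 and 1,3-related to C10 through C1.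

The sensitive groups are three:
- the catechol, which oxidizes in air to the o-quinone;
- the C7–O bond, a benzylic ether para to the C12 oxygen, which ionizes with protic and Lewis acids;
- the secondary acetate, which does not survive hydride or alkoxide.

The hard points are the quaternary benzylic C10, which carries an oxidized carbon and sits next to the C4 gem-dimethyl region, and the relay of configuration from C2 to C10. A further one is the order of the late operations, so that the acetate, the bridge and the free catechol never meet a reagent that destroys one of them.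

The strategy rests on one feature. C10 is bonded to arene carbon C9, to C20 and to C5, while C7 is an aryl carbinol carbon two atoms away from C5. A ring A β-keto ester (ketone at C5, ester C20 on C10) and an ortho-acetyl aryl triflate (carbonyl carbon C7, methyl C6) can therefore be joined at C9–C10 and at C5–C6.

## Retrosynthetic reasoning

**C11–O (24 to 22).** The C11 oxygen is removed first. An aryl electrophile that already carried it would have substituents on both sides of the reacting carbon C9, which would make the coupling at a quaternary centre unrealistic. In phenol 22 the only open ortho position of the C12 hydroxyl is C11, so an ortho-oxygenation to o-quinone 23 followed by reduction is regiochemically unambiguous. The forward reaction has to oxidize the phenol without touching the acetate or the bridge.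

**Acetate and phenol unmasking (22 to 21, 20 and 19).** The C2 acetate cannot pass through the hydride reduction, so it is installed late, and the phenol must not end up as the only acylated oxygen.
- An aryl methyl ether at C12 is avoided, because its cleavage at the end would need a boron or aluminium halide, which would ionize the C7–O bond and threaten the acetate.
- An aryl benzyl ether is avoided, because it would fall off during the hydrogenation of the C5–C6 alkene.
- Two silyl ethers are used instead, a tert-butyldiphenylsilyl ether at C2 and a triisopropylsilyl ether at C12. Both survive acid, hydrogenation and aluminium hydride, and both fall to fluoride (19 to 20).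
- Both hydroxyls are then acetylated (21), and the aryl acetate alone is removed by aminolysis (22). This costs one step and avoids any selective acylation.

**C7–O (19 to 18).** The bridge is cut at C7–O. In the forward direction, ionization of the C7 carbinol gives a cation stabilized by the para oxygen, and the C20 hydroxyl on the β face captures it. The configuration at C7 is then dictated by the tether, so the C7 epimers of diol 18 converge.

**Oxidation levels and C5 (18 to 17 and 16).** Diol 18 comes from keto ester 17 by reduction of the C7 ketone and the C20 ester. 17 comes from enone 16 by saturation of C5–C6. The hydrogenation has to come before any ionization at C7: a C7 cation conjugated with the C5–C6 alkene could expel the C20 carbon and aromatize ring B. C5 is set in this step by addition to the α face.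

**Key disconnection (16 to 9 and 13).** Two bonds are cut, C9–C10 and C5–C6, which opens ring B and separates ring A from the arene. This gives β-keto ester 9 and aryl triflate 13, each made in a few steps. Forward, a palladium-catalysed α-arylation must create the quaternary C10 with the aryl group cis to the C2 oxygen, and the acetyl methyl group must then condense onto the C5 ketone. Other cuts were less attractive: C7–C8 or C5–C10 would leave the quaternary C10–aryl bond to be made on a more elaborate substrate.

**Ring A (9 to 8, 6, 4, 1 and 2).** Silyl ether 9 comes from alcohol 8, the Dieckmann product of lactone ester 6. 6 comes from lactone 4 by oxidative cleavage of the terminal alkene. 4 is the union of the dianion of acid 1 with epoxide 2, which supplies the C2 stereocenter from a commercial single enantiomer. An ester enolate opening a γ,δ-epoxy ester was not used: the enolate would deprotonate the epoxy ester, which then closes to a cyclopropane, and any alkoxide formed would lactonize unpredictably. Here lactonization is accepted and used, because the lactone is itself a competent acyl donor in the Dieckmann step.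

**Arene (13 to 12, 11 and 10).** Triflate 13 comes from the chelated phenol 12. 12 comes from diol 11 by silylation of the hydroxyl that is not hydrogen-bonded, and 11 from resorcinol 10 by C-acetylation.

## Alternatives that were turned down

**Alternative 1: bridging oxa-Pictet–Spengler closure.**
- Disconnection: C7–O and C7–C8 of A1, the 11,12-dibenzyl ether of 24.
- Forward key step: a Lewis acid turns the seco hydroxy aldehyde A2 into a six-membered cyclic oxocarbenium ion (O, C20, C10, C5, C6, C7). Arene carbon C8, para to the C12 benzyloxy group, attacks C7 and closes ring B and the bridge together.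
- For: C7 is set by the tether, both catechol oxygens are carried from the start, and one hydrogenolysis ends the synthesis. On the endgame it is stronger than the chosen route, which needs a late oxygenation at the hindered C11.
- Against: A2 already contains C2, C5 and the quaternary C10 bearing an aryl ring with an ortho benzyloxy group. The hardest bond of the molecule, C9–C10, is not made by the key step but pushed back into a long linear preparation of A2. The Lewis acid also meets a hindered benzyl ether and an enolizable aldehyde.
- Comparison: the chosen strategy offers a convergent union of two simple fragments that creates C10 directly.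

**Alternative 2: ring expansion of a cyclopentanone-derived siloxycyclopropane with arene capture.**
- Disconnection: C9–C10 of A3, together with the C2–C10 bond of the bicyclic precursor A4.
- Forward key step: a one-electron ferric oxidant opens the internal cyclopropane bond of A4. Ring A expands to the C2 cyclohexanone, and the tertiary C10 radical or cation closes ring B on arene carbon C9.
- For: one step gives the quaternary C10, the ring A ketone and ring B, with a trans fusion expected from a chair-like closure controlled by C5. It avoids a metal-catalysed coupling at a hindered carbon, and on that point it is stronger.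
- Against: C9 is meta to the methoxy group and not activated, so halogen transfer to the C10 radical or loss of a proton to an enone can compete. C2 arrives as a ketone, and hydride from the open α face would give the axial 2β alcohol, not the needed equatorial one. C7 and C11 carry no oxygen, so two further C–H oxidations follow. A4 needs its own asymmetric synthesis.
- Comparison: the chosen strategy brings C2 with its configuration from a commercial epoxide and C7 and C20 at usable oxidation levels.

**Alternative 3: Ireland–Claisen rearrangement of an alkenyl isochromanone.**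
- Disconnection: C5–C10 of acid A5, traced back to lactone A6, in which C7 is still bonded to the lactone oxygen.
- Forward key step: the silyl ketene acetal of A6 undergoes a [3,3] shift through the boat transition state enforced by the lactone ring. C5–C10 forms as C7–O breaks, which gives the dihydronaphthalene acid A5.
- For: the shift is concerted and transfers the configuration of the benzylic carbon of A6 to C10 and C5. This is a more reliable control of C10 than the face selection of the chosen route. C20 arrives as the acid.
- Against: the bond forms between a fully substituted ketene acetal carbon and an alkene carbon bearing a tertiary alkyl group, a very congested transition state. Ring A still has to be closed by metathesis, and its C2=C3 alkene hydrated with control of regiochemistry and face. The C7 and C11 oxygens also remain to be introduced.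
- Comparison: the chosen strategy delivers ring A complete, with the C2 oxygen in place, in the same step that forms ring B.

Key step: step 8

## Route

Remarks on the chemistry:
- Epoxide 2 is taken as the commercial single enantiomer.
- β-Keto esters 8 and 9 are mixtures of C1 epimers and enol; this is immaterial, because that carbon becomes the quaternary C10.
- Diol 18 is a mixture of C7 epimers that converges in step 11.
- XPhos is 2-dicyclohexylphosphino-2',4',6'-triisopropylbiphenyl; IBX is 2-iodoxybenzoic acid.

Step 1
Reactants: 1 isobutyric acid; 2 (2R)-2-(but-3-en-1-yl)oxirane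
Product: 4 (5R)-5-(but-3-en-1-yl)-3,3-dimethyloxolan-2-one, via hydroxy acid 3 (not isolated)
Conditions: LiN(iPr)2 (2.2 equiv, commercial solution), THF, 0 to 45 °C; aq. HCl; TsOH·H2O (cat.), toluene, 80 °C
Reagents that add atoms: none
Why: Alkylation of a carboxylic acid dianion with an epoxide: the α-carbanion of dilithiated 1 attacks the unsubstituted epoxide carbon in an SN2 opening that leaves the stereocenter of 2 untouched, and hydroxy acid 3 closes to the five-membered lactone on acidification, helped by the gem-dimethyl group.

Step 2
Reactants: 4 (5R)-5-(but-3-en-1-yl)-3,3-dimethyloxolan-2-one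
Product: 6 methyl 3-[(2R)-4,4-dimethyl-5-oxooxolan-2-yl]propanoate, via aldehyde 5 (not isolated)
Conditions: O3, NaOH (5 equiv), MeOH/CH2Cl2, −78 °C; aq. HCl to pH 3
Reagents that add atoms: ozone, [O-][O+]=O; methanol, CO
Why: Ozonolysis in methanolic NaOH converts a terminal alkene directly into a methyl ester, since aldehyde 5 is oxidized by ozone as its methyl hemiacetal while the terminal carbon leaves as formate; the hindered lactone should survive at −78 °C, and any opened material recloses on acidic work-up.

Step 3
Reactants: 6 methyl 3-[(2R)-4,4-dimethyl-5-oxooxolan-2-yl]propanoate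
Product: 8 methyl (5R)-5-hydroxy-3,3-dimethyl-2-oxocyclohexane-1-carboxylate, via hydroxy pimelate 7 (not isolated)
Conditions: NaOMe (2.5 equiv), MeOH/toluene, 70 °C; AcOH, 0 °C
Reagents that add atoms: none
Why: Dieckmann condensation under equilibrating conditions: methoxide opens the lactone to pimelate 7, whose only enolizable α-carbon acylates the neopentyl ester, and deprotonation of the β-keto ester pulls every lactone and diester equilibrium to one product; the carbinol carbon is γ to both carbonyls, so neither β-elimination nor epimerization can reach it.

Step 4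
Reactants: 8 methyl (5R)-5-hydroxy-3,3-dimethyl-2-oxocyclohexane-1-carboxylate
Product: 9 methyl (5R)-5-[(tert-butyldiphenylsilyl)oxy]-3,3-dimethyl-2-oxocyclohexane-1-carboxylate
Conditions: TBDPSCl, imidazole, DMF, 25 °C
Reagents that add atoms: tert-butyl(chloro)diphenylsilane, CC(C)(C)[Si](Cl)(c1ccccc1)c1ccccc1
Why: Standard silylation of a secondary alcohol; the tert-butyldiphenylsilyl ether is chosen because it should withstand the hot sulfonic acid of step 8 and the acid of step 11.

Step 5
Reactants: 10 4-isopropylresorcinol
Product: 11 1-(2,4-dihydroxy-5-isopropylphenyl)ethan-1-one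
Conditions: AcOH, BF3·OEt2, 90 °C
Reagents that add atoms: acetic acid, CC(=O)O
Why: Friedel–Crafts C-acylation of a resorcinol (Nencki type): the carbon para to one hydroxyl and ortho to the other is the most nucleophilic open position, the carbon between the two hydroxyls is flanked twice, and chelation of boron by the new ortho-hydroxy ketone stops the reaction after one acylation.

Step 6
Reactants: 11 1-(2,4-dihydroxy-5-isopropylphenyl)ethan-1-one
Product: 12 1-[2-hydroxy-5-isopropyl-4-(triisopropylsilyloxy)phenyl]ethan-1-one
Conditions: TIPSCl (1.1 equiv), imidazole, DMF, 0 to 25 °C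
Reagents that add atoms: chlorotri(propan-2-yl)silane, CC(C)[Si](Cl)(C(C)C)C(C)C
Why: Selective silylation: the 2-hydroxyl is held in a hydrogen bond to the acetyl carbonyl, so the 4-hydroxyl reacts alone, and the bulky aryl silyl ether should tolerate K3PO4, acid, hydrogenation and iBu2AlH.

Step 7
Reactants: 12 1-[2-hydroxy-5-isopropyl-4-(triisopropylsilyloxy)phenyl]ethan-1-one
Product: 13 2-acetyl-4-isopropyl-5-[(triisopropylsilyl)oxy]phenyl trifluoromethanesulfonate
Conditions: Tf2O, pyridine, CH2Cl2, 0 °C
Reagents that add atoms: trifluoromethanesulfonic anhydride, O=S(=O)(OS(=O)(=O)C(F)(F)F)C(F)(F)F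
Why: O-Sulfonylation of the chelated phenol with the anhydride and pyridine, a routine way to turn an ortho-hydroxy aryl ketone into a cross-coupling electrophile.

Step 8
Reactants: 9 methyl (5R)-5-[(tert-butyldiphenylsilyl)oxy]-3,3-dimethyl-2-oxocyclohexane-1-carboxylate; 13 2-acetyl-4-isopropyl-5-[(triisopropylsilyl)oxy]phenyl trifluoromethanesulfonate
Product: 16 methyl (2S,10R)-2-[(tert-butyldiphenylsilyl)oxy]-7-oxo-12-[(triisopropylsilyl)oxy]abieta-5,8,11,13-tetraen-20-oate, via arylated diketone 14 (not isolated), via aldol adduct 15 (not isolated)
Conditions: Pd2(dba)3 (2.5 mol %), XPhos (10 mol %), K3PO4 (3 equiv), toluene, 80 °C; filtration through Celite; TsOH·H2O (0.3 equiv), toluene, 100 °C, 4 Å molecular sieves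
Reagents that add atoms: none
Why: Zerovalent palladium inserts into the Ar–OTf bond of 13 (the ortho acetyl group makes the arene electron-poor and speeds this up), the potassium enolate of 9 (the β-keto ester C–H is the only acidic site, since C4 is quaternary and the acetyl group of 13 is roughly ten pK units weaker) replaces triflate on palladium, and reductive elimination from the carbon-bound enolate forms C9–C10 and the quaternary C10 of 14. The closest known reaction is the palladium-catalysed α-arylation of 1,3-dicarbonyl compounds and α-substituted ketones with aryl halides and sulfonates under K3PO4. C10 is controlled by the substrate: in the half-chair enolate the C2 silyloxy group sits equatorial (the axial conformer would clash with the axial C4 methyl), that axial methyl shields the face carrying H2, and the bulky arylpalladium unit bonds to the opposite face, so the aryl group should end up cis to the C2 oxygen with the ester axial, which is also the more stable arrangement. After filtration the acid stage is the ring-closing half of a Robinson annulation on the 1,5-diketone: the enol of the acetyl group (C6), the only enolizable position left, adds to the protonated C5 ketone in a 6-(enolexo)-exo-trig closure of ring B to give 15, and water can only be lost toward C6 because C4 and C10 carry no hydrogen, which gives enone 16. Acid and not base is used for this stage because under acid the methyl ester on C10 is not an electrophile, so the competing six-membered Claisen closure onto C20 is shut off. The step needs C- over O-arylation (secured by the soft palladium enolate), a single enolizable site in each stage, and face selection at C10, which cannot epimerize once formed.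

Step 9
Reactants: 16 methyl (2S,10R)-2-[(tert-butyldiphenylsilyl)oxy]-7-oxo-12-[(triisopropylsilyl)oxy]abieta-5,8,11,13-tetraen-20-oate
Product: 17 methyl (2S,5S,10R)-2-[(tert-butyldiphenylsilyl)oxy]-7-oxo-12-[(triisopropylsilyl)oxy]abieta-8,11,13-trien-20-oate
Conditions: H2 (3 atm), 10% Pd/C, EtOAc, 25 °C
Reagents that add atoms: none
Why: Heterogeneous hydrogenation of the enone C=C with syn addition: the β face carries the axial ester on C10 and the axial methyl on C4, so the alkene should adsorb through the α face and receive H5 trans to C20 (trans A/B fusion); the electron-rich aryl ketone is reduced far more slowly in a neutral aprotic solvent.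

Step 10
Reactants: 17 methyl (2S,5S,10R)-2-[(tert-butyldiphenylsilyl)oxy]-7-oxo-12-[(triisopropylsilyl)oxy]abieta-8,11,13-trien-20-oate
Product: 18 (2S,5S,10R)-2-[(tert-butyldiphenylsilyl)oxy]-12-[(triisopropylsilyl)oxy]abieta-8,11,13-triene-7,20-diol
Conditions: iBu2AlH (6 equiv), toluene, −78 to 25 °C; aq. potassium sodium tartrate
Reagents that add atoms: none
Why: Aluminium hydride reduction of the ketone and the neopentyl ester; excess reagent and warming are used so that any bridged lactol formed from the 7β alkoxide is reduced through its open form, both silyl ethers are inert to this hydride, and the new C7 center needs no control.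

Step 11
Reactants: 18 (2S,5S,10R)-2-[(tert-butyldiphenylsilyl)oxy]-12-[(triisopropylsilyl)oxy]abieta-8,11,13-triene-7,20-diol
Product: 19 (2S,5S,7S,10R)-2-[(tert-butyldiphenylsilyl)oxy]-7,20-epoxy-12-[(triisopropylsilyl)oxy]abieta-8,11,13-triene
Conditions: camphorsulfonic acid (0.2 equiv), CH2Cl2, 25 °C
Reagents that add atoms: none
Why: Acid-catalysed SN1 etherification: either C7 epimer ionizes to the benzylic cation stabilized by the para silyloxy group, and the C20 hydroxyl on the β face can only bond to the β lobe, closing the six-membered ring O–C20–C10–C9–C8–C7, so the tether sets C7; loss of a proton toward C6 is reversible under the same acid, so the bridged ether is the sink.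

Step 12
Reactants: 19 (2S,5S,7S,10R)-2-[(tert-butyldiphenylsilyl)oxy]-7,20-epoxy-12-[(triisopropylsilyl)oxy]abieta-8,11,13-triene
Product: 20 (2S,5S,7S,10R)-7,20-epoxyabieta-8,11,13-triene-2,12-diol
Conditions: Bu4NF (3 equiv), THF, 0 to 25 °C; aq. NH4Cl
Reagents that add atoms: none
Why: Fluoride cleavage of both silyl ethers, the aryl ether quickly and the secondary tert-butyldiphenylsilyl ether more slowly; nothing else in 19 is fluoride-sensitive.

Step 13
Reactants: 20 (2S,5S,7S,10R)-7,20-epoxyabieta-8,11,13-triene-2,12-diol
Product: 21 (2S,5S,7S,10R)-7,20-epoxyabieta-8,11,13-triene-2,12-diyl diacetate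
Conditions: Ac2O, pyridine, DMAP (cat.), CH2Cl2, 25 °C
Reagents that add atoms: acetic anhydride, CC(=O)OC(C)=O
Why: Exhaustive DMAP-catalysed acetylation of the equatorial secondary alcohol and the phenol, which removes any need to tell the two hydroxyls apart at this stage.

Step 14
Reactants: 21 (2S,5S,7S,10R)-7,20-epoxyabieta-8,11,13-triene-2,12-diyl diacetate
Product: 22 (2S,5S,7S,10R)-12-hydroxy-7,20-epoxyabieta-8,11,13-trien-2-yl acetate
Conditions: pyrrolidine (1.5 equiv), CH2Cl2, 0 °C
Reagents that add atoms: none
Why: Chemoselective aminolysis: an aryl ester is a far better acyl donor than an alkyl ester because phenoxide is the leaving group, so the secondary amine should remove only the C12 acetate.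

Step 15
Reactants: 22 (2S,5S,7S,10R)-12-hydroxy-7,20-epoxyabieta-8,11,13-trien-2-yl acetate
Product: 24 (2S,5S,7S,10R)-11,12-dihydroxy-7,20-epoxyabieta-8,11,13-trien-2-yl acetate, via o-quinone 23 (not isolated)
Conditions: IBX (1.2 equiv), DMF, 25 °C; then aq. Na2S2O4, argon
Reagents that add atoms: 2-iodoxybenzoic acid (IBX), O=C1OI(=O)(O)c2ccccc12
Why: Regioselective ortho-oxygenation of a phenol with a pentavalent iodine reagent: the phenol binds iodine and oxygen is delivered within the complex to the only free ortho carbon, C11, to give o-quinone 23, which dithionite reduces in the same flask to the catechol; the bridgehead C7–H lies in the arene plane, so no quinone methide tautomer can form.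

## Compound list

1 | isobutyric acid (2-methylpropanoic acid) | CC(C)C(=O)O | starting material
2 | (2R)-2-(but-3-en-1-yl)oxirane [(R)-1,2-epoxy-5-hexene] | C=CCC[C@@H]1CO1 | starting material
3 | (4R)-4-hydroxy-2,2-dimethyloct-7-enoic acid | OC(=O)C(C)(C)C[C@H](O)CCC=C | intermediate (not isolated)
4 | (5R)-5-(but-3-en-1-yl)-3,3-dimethyloxolan-2-one | O=C1O[C@H](CCC=C)CC1(C)C | intermediate
5 | 3-[(2R)-4,4-dimethyl-5-oxooxolan-2-yl]propanal | O=CCC[C@@H]1CC(C)(C)C(=O)O1 | intermediate (not isolated)
6 | methyl 3-[(2R)-4,4-dimethyl-5-oxooxolan-2-yl]propanoate | COC(=O)CC[C@@H]1CC(C)(C)C(=O)O1 | intermediate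
7 | dimethyl (4R)-4-hydroxy-2,2-dimethylheptanedioate | COC(=O)C(C)(C)C[C@H](O)CCC(=O)OC | intermediate (not isolated)
8 | methyl (5R)-5-hydroxy-3,3-dimethyl-2-oxocyclohexane-1-carboxylate (C1 epimers and enol) | COC(=O)C1C[C@@H](O)CC(C)(C)C1=O | intermediate
9 | methyl (5R)-5-[(tert-butyldiphenylsilyl)oxy]-3,3-dimethyl-2-oxocyclohexane-1-carboxylate (C1 epimers and enol) | COC(=O)C1C[C@@H](O[Si](c2ccccc2)(c2ccccc2)C(C)(C)C)CC(C)(C)C1=O | intermediate
10 | 4-isopropylresorcinol [4-(propan-2-yl)benzene-1,3-diol] | CC(C)c1ccc(O)cc1O | starting material
11 | 1-(2,4-dihydroxy-5-isopropylphenyl)ethan-1-one | CC(=O)c1cc(C(C)C)c(O)cc1O | intermediate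
12 | 1-[2-hydroxy-5-isopropyl-4-(triisopropylsilyloxy)phenyl]ethan-1-one | CC(=O)c1cc(C(C)C)c(O[Si](C(C)C)(C(C)C)C(C)C)cc1O | intermediate
13 | 2-acetyl-4-isopropyl-5-[(triisopropylsilyl)oxy]phenyl trifluoromethanesulfonate | CC(=O)c1cc(C(C)C)c(O[Si](C(C)C)(C(C)C)C(C)C)cc1OS(=O)(=O)C(F)(F)F | intermediate
14 | methyl (1S,5S)-1-{2-acetyl-4-isopropyl-5-[(triisopropylsilyl)oxy]phenyl}-5-[(tert-butyldiphenylsilyl)oxy]-3,3-dimethyl-2-oxocyclohexane-1-carboxylate (aryl cis to the silyloxy group) | COC(=O)[C@]1(c2cc(O[Si](C(C)C)(C(C)C)C(C)C)c(C(C)C)cc2C(C)=O)C[C@@H](O[Si](c2ccccc2)(c2ccccc2)C(C)(C)C)CC(C)(C)C1=O | intermediate (not isolated)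
15 | methyl (2S,10S)-2-[(tert-butyldiphenylsilyl)oxy]-5-hydroxy-7-oxo-12-[(triisopropylsilyl)oxy]abieta-8,11,13-trien-20-oate (C5 not defined) | COC(=O)[C@]12C[C@@H](O[Si](c3ccccc3)(c3ccccc3)C(C)(C)C)CC(C)(C)C1(O)CC(=O)c1cc(C(C)C)c(O[Si](C(C)C)(C(C)C)C(C)C)cc21 | intermediate (not isolated)
16 | methyl (2S,10R)-2-[(tert-butyldiphenylsilyl)oxy]-7-oxo-12-[(triisopropylsilyl)oxy]abieta-5,8,11,13-tetraen-20-oate | COC(=O)[C@]12C[C@@H](O[Si](c3ccccc3)(c3ccccc3)C(C)(C)C)CC(C)(C)C1=CC(=O)c1cc(C(C)C)c(O[Si](C(C)C)(C(C)C)C(C)C)cc21 | intermediate
17 | methyl (2S,5S,10R)-2-[(tert-butyldiphenylsilyl)oxy]-7-oxo-12-[(triisopropylsilyl)oxy]abieta-8,11,13-trien-20-oate | COC(=O)[C@]12C[C@@H](O[Si](c3ccccc3)(c3ccccc3)C(C)(C)C)CC(C)(C)[C@@H]1CC(=O)c1cc(C(C)C)c(O[Si](C(C)C)(C(C)C)C(C)C)cc21 | intermediate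
18 | (2S,5S,10R)-2-[(tert-butyldiphenylsilyl)oxy]-12-[(triisopropylsilyl)oxy]abieta-8,11,13-triene-7,20-diol (C7 epimers) | OC[C@]12C[C@@H](O[Si](c3ccccc3)(c3ccccc3)C(C)(C)C)CC(C)(C)[C@@H]1CC(O)c1cc(C(C)C)c(O[Si](C(C)C)(C(C)C)C(C)C)cc21 | intermediate
19 | (2S,5S,7S,10R)-2-[(tert-butyldiphenylsilyl)oxy]-7,20-epoxy-12-[(triisopropylsilyl)oxy]abieta-8,11,13-triene | CC(C)(C)[Si](c4ccccc4)(c4ccccc4)O[C@H]1CC(C)(C)[C@@H]2C[C@@H]3OC[C@@]2(C1)c1c3cc(C(C)C)c(O[Si](C(C)C)(C(C)C)C(C)C)c1 | intermediate
20 | (2S,5S,7S,10R)-7,20-epoxyabieta-8,11,13-triene-2,12-diol | O[C@H]1CC(C)(C)[C@@H]2C[C@@H]3OC[C@@]2(C1)c1c3cc(C(C)C)c(O)c1 | intermediate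
21 | (2S,5S,7S,10R)-7,20-epoxyabieta-8,11,13-triene-2,12-diyl diacetate | CC(=O)O[C@H]1CC(C)(C)[C@@H]2C[C@@H]3OC[C@@]2(C1)c1c3cc(C(C)C)c(OC(C)=O)c1 | intermediate
22 | (2S,5S,7S,10R)-12-hydroxy-7,20-epoxyabieta-8,11,13-trien-2-yl acetate | CC(=O)O[C@H]1CC(C)(C)[C@@H]2C[C@@H]3OC[C@@]2(C1)c1c3cc(C(C)C)c(O)c1 | intermediate
23 | (2S,5S,7S,10R)-7,20-epoxy-11,12-dioxoabieta-8,13-dien-2-yl acetate | CC(=O)O[C@H]1CC(C)(C)[C@@H]2C[C@@H]3OC[C@@]2(C1)C1=C3C=C(C(C)C)C(=O)C1=O | intermediate (not isolated)
24 | (2S,5S,7S,10R)-11,12-dihydroxy-7,20-epoxyabieta-8,11,13-trien-2-yl acetate (2α-acetoxy, 5α-H, 7β,20-epoxy) | CC(=O)O[C@H]1CC(C)(C)[C@@H]2C[C@@H]3OC[C@@]2(C1)c1c3cc(C(C)C)c(O)c1O | target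

## Step count and least certain steps

Total: 15 steps. Longest linear sequence: 12 steps (steps 1–4, then 8–15). The arene branch (steps 5–7) joins at step 8.

**Step 8 (key step).** Three processes can go wrong.
- Reductive elimination at a carbon that becomes quaternary may be slow, so that S–O cleavage of the triflate or reduction of the arylpalladium intermediate wins.
- If the basic stage is heated too long, the acetyl enolate may close onto the ester (Claisen closure) before the acid stage.
- Addition to the C5 ketone, which lies between two fully substituted carbons, may be sluggish.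

Face selection at C10 could also erode, because stereoelectronic (axial) attack favours the face that the C4 methyl shields.

Fallback, from 13 and 9, returning at 14: the triflate is converted with (Bu3Sn)2, Pd(PPh3)4 and LiCl into 1-[5-isopropyl-2-(tributylstannyl)-4-(triisopropylsilyloxy)phenyl]ethan-1-one F1. Tin–lead exchange with Pb(OAc)4 and catalytic Hg(OAc)2 gives {2-acetyl-4-isopropyl-5-[(triisopropylsilyl)oxy]phenyl}lead triacetate F2. This tetravalent lead reagent arylates β-keto ester 9 in CHCl3 with pyridine (Pinhey arylation), a ligand coupling that is known to build hindered quaternary α-aryl β-keto esters. The product is 14, which is then taken through the acid stage of step 8 unchanged.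

**Step 9.** The alkene lies between two fully substituted carbons and may adsorb slowly. Long exposure then invites hydrogenolysis at the benzylic C7 carbonyl or some addition from the β face.

Fallback, from 16, returning at 17: a Birch-type dissolving-metal reduction of the enone (Li, NH3/THF, −78 °C, one equivalent of tBuOH, NH4Cl quench). The C5 carbanion is protonated axially under stereoelectronic control, which favours the trans fusion, and the carbonyl is protected as its enolate until the quench. This fallback makes no compound outside the list (F0).

**Step 3.** The free hydroxyl may interfere: closure may be incomplete, or the hydroxy keto ester may lactonize onto its own ester during work-up.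

Fallback, from 6, returning at 9: 6 is saponified with LiOH and, without acidification, persilylated with TBDPSCl and imidazole. The silyl esters are cleaved with K2CO3 in aqueous methanol to give (4R)-4-[(tert-butyldiphenylsilyl)oxy]-2,2-dimethylheptanedioic acid F3. Esterification with Me3SiCHN2 gives dimethyl (4R)-4-[(tert-butyldiphenylsilyl)oxy]-2,2-dimethylheptanedioate F4. An ordinary Dieckmann condensation (KOtBu, THF) then gives 9 directly.

**Step 11.** Ionization may be slow with the silyloxy donor, or loss of a proton toward C6 may drain material to the styrene faster than it returns.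

Fallback, from 18, returning at 20: desilylation first with Bu4NF gives (2S,5S,10R)-abieta-8,11,13-triene-2,7,12,20-tetraol F5. Its para-hydroxybenzylic alcohol forms a para-quinone methide under very mild acid (AcOH), and the C20 hydroxyl adds to it intramolecularly. The product is 20.

**Step 15.** Oxygen delivery to C11 is hindered by the C1 methylene and the C20 bridge, so the electron-rich phenol may be over-oxidized before the quinone is reduced.

Fallback, from 22, returning at 24: ortho-benzoyloxylation of the phenol with dibenzoyl peroxide in hot CHCl3 gives (2S,5S,7S,10R)-11-(benzoyloxy)-12-hydroxy-7,20-epoxyabieta-8,11,13-trien-2-yl acetate F6. Acyl migration between the two catechol oxygens is immaterial. The aryl benzoate is removed by aminolysis with pyrrolidine, as in step 14, to give 24.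

## Further compounds

F1 | step 8 | 1-[5-isopropyl-2-(tributylstannyl)-4-(triisopropylsilyloxy)phenyl]ethan-1-one | CC(=O)c1cc(C(C)C)c(O[Si](C(C)C)(C(C)C)C(C)C)cc1[Sn](CCCC)(CCCC)CCCC
F2 | step 8 | {2-acetyl-4-isopropyl-5-[(triisopropylsilyl)oxy]phenyl}lead triacetate | CC(=O)c1cc(C(C)C)c(O[Si](C(C)C)(C(C)C)C(C)C)cc1[Pb](OC(C)=O)(OC(C)=O)OC(C)=O
F0 | step 9 | none | none
F3 | step 3 | (4R)-4-[(tert-butyldiphenylsilyl)oxy]-2,2-dimethylheptanedioic acid | OC(=O)C(C)(C)C[C@H](O[Si](c1ccccc1)(c1ccccc1)C(C)(C)C)CCC(=O)O
F4 | step 3 | dimethyl (4R)-4-[(tert-butyldiphenylsilyl)oxy]-2,2-dimethylheptanedioate | COC(=O)C(C)(C)C[C@H](O[Si](c1ccccc1)(c1ccccc1)C(C)(C)C)CCC(=O)OC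
F5 | step 11 | (2S,5S,10R)-abieta-8,11,13-triene-2,7,12,20-tetraol (C7 epimers) | OC[C@]12C[C@@H](O)CC(C)(C)[C@@H]1CC(O)c1cc(C(C)C)c(O)cc21
F6 | step 15 | (2S,5S,7S,10R)-11-(benzoyloxy)-12-hydroxy-7,20-epoxyabieta-8,11,13-trien-2-yl acetate | CC(=O)O[C@H]1CC(C)(C)[C@@H]2C[C@@H]3OC[C@@]2(C1)c1c3cc(C(C)C)c(O)c1OC(=O)c1ccccc1
A1 | alternative 1 | (2S,5S,7S,10R)-11,12-bis(benzyloxy)-7,20-epoxyabieta-8,11,13-trien-2-yl acetate | CC(=O)O[C@H]1CC(C)(C)[C@@H]2C[C@@H]3OC[C@@]2(C1)c1c3cc(C(C)C)c(OCc2ccccc2)c1OCc1ccccc1
A2 | alternative 1 | 2α-acetoxy-11,12-bis(benzyloxy)-20-hydroxy-7,8-secoabieta-8,11,13-trien-7-al | CC(=O)O[C@H]1CC(C)(C)[C@H](CC=O)[C@](CO)(C1)c1ccc(C(C)C)c(OCc2ccccc2)c1OCc1ccccc1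
A3 | alternative 2 | (5S,10R)-20-(benzyloxy)-12-methoxyabieta-8,11,13-trien-2-one | O=C1CC(C)(C)[C@@H]2CCc3cc(C(C)C)c(OC)cc3[C@@]2(COCc2ccccc2)C1
A4 | alternative 2 | 5-(benzyloxymethyl)-4-[2-(3-isopropyl-4-methoxyphenyl)ethyl]-3,3-dimethyl-1-(trimethylsilyloxy)bicyclo[3.1.0]hexane (one diastereomer, as in the SMILES) | C[Si](C)(C)O[C@]12C[C@@]1(COCc1ccccc1)[C@@H](CCc1ccc(OC)c(C(C)C)c1)C(C)(C)C2
A5 | alternative 3 | (1R,2S)-1-allyl-6-isopropyl-7-methoxy-2-(2-methylbut-3-en-2-yl)-1,2-dihydronaphthalene-1-carboxylic acid | OC(=O)[C@]1(CC=C)[C@H](C(C)(C)C=C)C=Cc2cc(C(C)C)c(OC)cc12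
A6 | alternative 3 | (1S)-4-allyl-1-[(1E)-3,3-dimethylpenta-1,4-dien-1-yl]-7-isopropyl-6-methoxyisochroman-3-one (C4 not defined) | O=C1O[C@@H](/C=C/C(C)(C)C=C)c2cc(C(C)C)c(OC)cc2C1CC=C
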